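The atom numbers C1 to C15 used throughout are the germacrane numbers of the target. C1 to C10 form the ring, C11 to C13 the acrylate part of the lactone, C14 is the ester carbon on C10, and C15 is the methyl on C4.

## The problem

The target is a ten-membered carbocycle (C1 to C10). It is fused at C6–C7 to an α-methylene-γ-butyrolactone (O6, C12, C11, C13). It carries a C4–C5 oxirane, a methacrylate on O8, an acetate on O9 and a methyl ester (C14) on C10.

The SMILES reads as 4R,5S,6R,7R,8S,9S. C2 and C9 are cis on C1=C10, C3 and C6 are cis on the oxirane, and H6 and H7 are cis. Both unsaturation sites are therefore ring-cis and the lactone is cis-fused.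

The hardest features are the medium ring, whose closure is slow and strained, and the six contiguous stereocentres C4 to C9 that sit on it.

Three stereochemical relations can be used. O8 and O9 are threo. O6, C11 and O8 lie on one ring face. O5 and O6 are threo, which is what a peracid gives with a Z-allylic alcohol under A1,3 control. C8 can therefore control C7 and C6, and C6 can control C5 and C4.

Three conjugate acceptors, a trisubstituted oxirane and two secondary esters rule out strong base, strong acid and nucleophilic amines late in the route.

The feature that makes the key step possible is the C6–C7 ring bond. It joins the carbinol carbon C6 to C7, and C7 is the γ-carbon of the 2-(methoxycarbonyl)allyl unit C13–C11(C12)=C7. One allylmetal addition therefore creates the ring bond, the exocyclic methylene and the lactone precursor together.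

The same α-substituted acrylate pattern recurs at C9–C10(C14)=C1. The two ring-cis double bonds C1=C10 and C4=C5 fold the open chain so that C6 and C7 can meet.

## Retrosynthesis

**Lactone.** The first cut is the O6–C12 lactone bond of 21, which leads to the epoxy hydroxy ester 20. Opening here rather than at either ester on O8 or O9 frees O6–H, and that hydroxyl is the only handle able to steer the oxirane. With O8 already acylated, C12 has only one oxygen to close on. The forward step must be a transesterification mild enough for the oxirane and the acceptors.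

**Oxirane.** Removing the oxirane oxygen takes 20 back to the Z-allylic alcohol 19. Placing the oxygen after C6 is set uses the threo preference of a peracid. Nucleophilic addition to a preformed epoxy aldehyde would be expected to favour the erythro isomer. Compound 19 has two stereocentres fewer. The forward step must select one face of the only electron-rich double bond.

**Ring.** The C6–C7 ring bond of 19 is cut to give the open-chain enal bromide 17, which reacts through the allylzinc 18. Of the ten ring bonds, only this one yields two stereocentres, the methylene C13 and the lactone retron on closure. Both flanking partners, a Z-enal and a Z-bromomethyl enoate, are stable. The precursor is acyclic with two stereocentres. The forward step must be γ-selective, 1,2-selective and syn-selective.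

**Second acrylate unit.** C7=C11 is cut, so 17 comes through 16, 15 and 14 from the vinyl carbinol 12 and methyl 2-(bromomethyl)acrylate 13. An aldehyde at C7 would carry a β-acetoxy group and would not survive base, so the neutral olefin exchange is preferred. The methacrylate must go on after this step, because an allylic methacrylate beside a vinyl group would close to a butenolide.

**Diol.** C8–C9 is cut, so 12 comes through 11 and 10 from the formyl enoate 7 and allyl methoxymethyl ether 8 by way of the borane 9. This sets the threo diol and its absolute configuration in one reagent-controlled step. O9 emerges free and O8 masked, which is the differentiation the two esters need. Both precursors are achiral.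

**First acrylate unit.** C1–C10 is cut, so 7 comes through 6 and 5 from aldehyde 3 and methyl acrylate 4. The Morita–Baylis–Hillman adduct brings C10, C14 and C9 at once. Its allylic transposition places C2 cis to C9, which is the ring-cis geometry. An olefination reagent carrying a β-oxygen would eliminate.

**Chain.** Aldehyde 3 comes through 2 from nerol 1 by loss of the isopropylidene carbons. Nerol supplies C1 to C6 and C15 with the Z double bond already in place.

## Roads not taken

**Alternative 1:** The most obvious cut is C1=C10, closed by ring-closing metathesis of the seco-diene A1, which has a terminal olefin at C1 and an acrylate methylene on C10. The step would have to form a trisubstituted, electron-poor double bond inside a strained ten-membered ring from a 1,1-disubstituted partner. A1 also carries two further acrylate-type olefins (C11=C13 and the methacrylate) that can react in smaller rings. Its C9 carbinol would come from an acrylate addition to a chiral aldehyde with weak stereocontrol. The ring closure itself sets no stereocentre. The chosen closure uses polar reactivity that none of the other olefins shares, and it sets C6 and C7 as it closes.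

**Alternative 2:** C2–C3 is cut and C5–C10 reconnected. This is the anionic oxy-Cope rearrangement of the dialkenylcyclohexanol A2, followed by trapping of the ring-expanded enolate as the enol triflate A3 and methoxycarbonylation to bring in C14.

- A chair transition state from the cis-dialkenyl isomer can give only one ring-cis and one ring-trans double bond. With the alkoxide pseudo-equatorial, C4=C5 comes out ring-trans, as in A3, so the cis-oxirane would need a dihydroxylation, sulfonylation and inversion detour.
- The O6, C11, O8 triad must sit axial, equatorial, axial on the cyclohexane next to a fully substituted carbinol. This makes A2 crowded and long to build.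
- The chosen plan takes the Z olefin from nerol and builds the triad on an open chain.

**Alternative 3:** A temporary C1–C6 bond is added. The cis-fused bicyclic hydroxy ester A4 would be reached from an ortho-toluate by side-chain alkylation, Birch reduction, vinyl addition and six-ring metathesis. Halogenation at C10 and Grob fragmentation would then give the achiral ring-cis trienone A5.

- The ring expansion is short and both six-membered rings pass their cis geometry to the product.
- Against this, A5 holds no stereocentre, and its C7 methylene is acidic and skipped to the diene.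
- Any oxygen placed on C8 is β to the C6 ketone and eliminates before C11 can be attached to C7.
- The decoration would cost more steps than the whole chosen route, and it lacks a reliable source of absolute configuration.

Key step: step 13

Remark on the chemistry: the configuration is taken exactly as written in the SMILES (cis-fused lactone, cis-oxirane, C2 cis to C9). Racemic or undefined centres occur only where the next step destroys them (the carbinol of 5).

## Steps

Step 1
Reactants: 1 nerol
Product: 2 neryl tert-butyldimethylsilyl ether
Conditions: TBSCl, imidazole, CH2Cl2, 0 °C to rt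
Reagents that add atoms: tert-butyldimethylsilyl chloride CC(C)(C)[Si](C)(C)Cl
Why: Standard silylation of a primary alcohol; it masks O6 during chain building, while nerol supplies C1 to C6, C15 and the Z double bond C4=C5.

Step 2
Reactants: 2 neryl tert-butyldimethylsilyl ether
Product: 3 (4Z)-6-(tert-butyldimethylsilyloxy)-4-methylhex-4-enal
Conditions: O3 (1 equiv), pyridine, CH2Cl2, −78 °C; Me2S
Reagents that add atoms: ozone [O-][O+]=O
Why: Ozonolysis with one equivalent of ozone should cleave the isopropylidene double bond first, because the other trisubstituted olefin is deactivated inductively by the allylic silyloxy group; this lays C1 bare as an aldehyde.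

Step 3
Reactants: 3 (4Z)-6-(tert-butyldimethylsilyloxy)-4-methylhex-4-enal; 4 methyl acrylate
Product: 5 methyl (6Z)-8-(tert-butyldimethylsilyloxy)-3-hydroxy-6-methyl-2-methylideneoct-6-enoate (racemic carbinol)
Conditions: DABCO, MeOH, rt
Reagents that add atoms: none
Why: The Morita–Baylis–Hillman reaction of an unhindered aliphatic aldehyde brings C10, C14 and C9 in one atom-economic step; the carbinol centre is lost in step 4, so its configuration does not matter.

Step 4
Reactants: 5 methyl (6Z)-8-(tert-butyldimethylsilyloxy)-3-hydroxy-6-methyl-2-methylideneoct-6-enoate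
Product: 6 methyl (2Z,6Z)-2-(bromomethyl)-8-(tert-butyldimethylsilyloxy)-6-methylocta-2,6-dienoate
Conditions: NBS, Me2S, CH2Cl2, 0 °C
Reagents that add atoms: N-bromosuccinimide O=C1CCC(=O)N1Br
Why: Corey–Kim type activation of the hydroxyl is followed by SN2' attack of bromide on the methylene; Baylis–Hillman esters give the isomer with the alkyl chain trans to the ester, which places C2 cis to C9 as the ring needs.

Step 5
Reactants: 6 methyl (2Z,6Z)-2-(bromomethyl)-8-(tert-butyldimethylsilyloxy)-6-methylocta-2,6-dienoate
Product: 7 methyl (2E,6Z)-8-(tert-butyldimethylsilyloxy)-2-formyl-6-methylocta-2,6-dienoate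
Conditions: 4-methylmorpholine N-oxide, MeCN, 4 Å sieves, rt
Reagents that add atoms: 4-methylmorpholine N-oxide C[N+]1([O-])CCOCC1
Why: This is a Kornblum type oxidation in which the N-oxide oxygen displaces the activated allylic bromide and base-induced loss of the amine gives the aldehyde; the double bond is not touched, so its geometry is kept.

Step 6
Reactants: 7 methyl (2E,6Z)-8-(tert-butyldimethylsilyloxy)-2-formyl-6-methylocta-2,6-dienoate; 8 allyl methoxymethyl ether
Product: 10 methyl (2E,6Z)-8-(tert-butyldimethylsilyloxy)-2-[(1S,2S)-1-hydroxy-2-(methoxymethoxy)but-3-en-1-yl]-6-methylocta-2,6-dienoate, via (Z)-alkoxyallyl diisopinocampheylborane 9 (not isolated)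
Conditions: 8, s-BuLi, THF, −78 °C; (+)-Ipc2BOMe; BF3·OEt2; 7, −78 °C; then HOCH2CH2NH2
Reagents that add atoms: none
Why: In the Brown alkoxyallylboration the Z-alkoxyallylborane reacts through a closed chair, so the Z geometry gives the syn (threo) O8/O9 pair. The isopinocampheyl groups derived from (−)-α-pinene direct attack to the Re face of the aldehyde, giving 9S and hence 8S. The amine work-up avoids alkaline peroxide, which would attack the enoate.

Step 7
Reactants: 10 methyl (2E,6Z)-8-(tert-butyldimethylsilyloxy)-2-[(1S,2S)-1-hydroxy-2-(methoxymethoxy)but-3-en-1-yl]-6-methylocta-2,6-dienoate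
Product: 11 the (1S,2S)-1-acetoxy-2-(methoxymethoxy)but-3-en-1-yl analogue of 10 (O9 acetate)
Conditions: Ac2O, pyridine, DMAP (cat.), CH2Cl2, 0 °C
Reagents that add atoms: acetic anhydride CC(=O)OC(C)=O
Why: O9 is the only free hydroxyl, so the acetate of the target goes on without any selectivity problem and before an amine-sensitive allylic bromide is present.

Step 8
Reactants: 11 O9 acetate with O8 methoxymethyl ether
Product: 12 methyl (2E,6Z)-2-[(1S,2S)-1-acetoxy-2-hydroxybut-3-en-1-yl]-8-(tert-butyldimethylsilyloxy)-6-methylocta-2,6-dienoate
Conditions: ZnBr2, n-PrSH, CH2Cl2, 0 °C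
Reagents that add atoms: none
Why: Lewis acid thiolysis of the acetal is fast and non-basic, so the silyl ether should survive and the acetate should stay on O9; no oxirane is present yet.

Step 9
Reactants: 12 methyl (2E,6Z)-2-[(1S,2S)-1-acetoxy-2-hydroxybut-3-en-1-yl]-8-(tert-butyldimethylsilyloxy)-6-methylocta-2,6-dienoate; 13 methyl 2-(bromomethyl)acrylate
Product: 14 methyl (2Z,4S,5S,6E,10Z)-5-acetoxy-2-(bromomethyl)-12-(tert-butyldimethylsilyloxy)-4-hydroxy-6-(methoxycarbonyl)-10-methyldodeca-2,6,10-trienoate
Conditions: second-generation Hoveyda-Grubbs catalyst (cat.), 13 (excess), CH2Cl2, 40 °C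
Reagents that add atoms: none
Why: Cross metathesis of a terminal olefin with an α-substituted acrylate puts C11, C12 and C13 on C7 under neutral conditions; the trisubstituted olefins of 12 are inert. The product should have C8 trans to the ester (Z by the bromine priority), as methacrylate-type partners do.

Step 10
Reactants: 14 methyl (2Z,4S,5S,6E,10Z)-5-acetoxy-2-(bromomethyl)-12-(tert-butyldimethylsilyloxy)-4-hydroxy-6-(methoxycarbonyl)-10-methyldodeca-2,6,10-trienoate
Product: 15 the 4-(methacryloyloxy) derivative of 14 (O8 methacrylate)
Conditions: methacrylic anhydride, MgBr2·OEt2, i-Pr2NEt, CH2Cl2, 0 °C to rt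
Reagents that add atoms: methacrylic anhydride C=C(C)C(=O)OC(=O)C(C)=C
Why: The anhydride is activated by the magnesium salt and the base is hindered; this avoids nucleophilic amines, which would quaternise on the bromomethyl enoate, and keeps the time available for O9 to O8 acetyl migration short.

Step 11
Reactants: 15 O8 methacrylate, O6 silyl ether
Product: 16 methyl (2Z,4S,5S,6E,10Z)-5-acetoxy-2-(bromomethyl)-12-hydroxy-6-(methoxycarbonyl)-4-(methacryloyloxy)-10-methyldodeca-2,6,10-trienoate
Conditions: HF (48% aq), MeCN, 0 °C
Reagents that add atoms: none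
Why: Acidic fluoride removes a primary silyl ether without base or amine, so the esters and the allylic bromide are left alone.

Step 12
Reactants: 16 methyl (2Z,4S,5S,6E,10Z)-5-acetoxy-2-(bromomethyl)-12-hydroxy-6-(methoxycarbonyl)-4-(methacryloyloxy)-10-methyldodeca-2,6,10-trienoate
Product: 17 the corresponding (10Z)-12-oxo compound (Z-enal at C6)
Conditions: TEMPO (cat.), PhI(OAc)2, CH2Cl2, rt
Reagents that add atoms: none
Why: Oxoammonium oxidation of a primary allylic alcohol is near neutral and should keep the Z geometry of the neral-type enal.

Step 13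
Reactants: 17 open-chain Z-enal (C6) with the Z-2-(bromomethyl)enoate (C13, C11, C7)
Product: 19 methyl (6S,7S,8S,9S)-9-acetoxy-6-hydroxy-7-[1-(methoxycarbonyl)ethenyl]-8-(methacryloyloxy)-4-methylcyclodeca-1(10),4-diene-10-carboxylate (both ring double bonds ring-cis), via allylzinc bromide 18 (not isolated)
Conditions: activated Zn dust, THF/sat. aq NH4Cl, rt, slow addition of 17 (high dilution)
Reagents that add atoms: none
Why: Zinc inserts into the allylic C13–Br bond to give 18, which adds through its γ-carbon C7 to the C6 aldehyde (SE2') in a chair-like six-centre Zimmerman–Traxler transition state. The closest known reaction type is the intramolecular Barbier (Dreiding–Schmidt) allylation with 2-(bromomethyl)acrylates, which has precedent for ten-membered carbocycles. The one ring closed is the C1 to C10 carbocycle, by 10-exo-trig attack on the carbonyl, and slow addition keeps the concentration of 18 low against oligomerisation. The ring-cis double bonds C1=C10 and C4=C5 turn the chain back on itself, so C6 and C7 can meet without a transoid segment. At C7, A1,3 strain across the Z double bond C7=C11 holds H8 in the olefin plane, and C6 should bond to the face anti to C9; this puts C11 on the same ring face as O8. At C6, C5 equatorial and C8 axial in the chair give the syn adduct, that is H6 cis to H7, the relation of the cis-lactone. The step needs γ- over α-attack, 1,2- over 1,4-addition to the enal, and inertness towards four esters and the other acceptors, all of which are normal behaviour of ester-substituted allylzinc reagents. The C12 methyl ester should largely stay open under these buffered conditions, which leaves O6–H free for step 14.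

Step 14
Reactants: 19 ten-membered Z-allylic alcohol
Product: 20 methyl (4R,5S,6R,7S,8S,9S)-9-acetoxy-4,5-epoxy-6-hydroxy-7-[1-(methoxycarbonyl)ethenyl]-8-(methacryloyloxy)-4-methylcyclodec-1(10)-ene-10-carboxylate
Conditions: mCPBA, NaHCO3, CH2Cl2, 0 °C
Reagents that add atoms: 3-chloroperbenzoic acid O=C(OO)c1cccc(Cl)c1
Why: In this hydroxyl-directed Prilezhaev epoxidation, A1,3 strain between C3 and the C6 substituents places H6 in the olefin plane, and the hydrogen-bonded peracid attacks the face that carries O6, giving the threo epoxy alcohol (4R,5S). Medium-ring Z-allylic alcohols follow the same sense. C4=C5 is the only electron-rich double bond.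

Step 15
Reactants: 20 epoxy hydroxy ester
Product: 21 target CNP0153978.6
Conditions: DBU (cat.), CH2Cl2, 0 °C to rt
Reagents that add atoms: none
Why: This 5-exo-trig transesterification of O6 onto the C12 methyl ester is fast because O6 and C11 are cis. O8 and O9 are already acylated, so only the 6,12-lactone can form, and no stereocentre is touched.

## Compound list

1 | nerol, (2Z)-3,7-dimethylocta-2,6-dien-1-ol | CC(C)=CCC/C(C)=C\CO | starting material
2 | neryl tert-butyldimethylsilyl ether | CC(C)=CCC/C(C)=C\CO[Si](C)(C)C(C)(C)C | intermediate
3 | (4Z)-6-(tert-butyldimethylsilyloxy)-4-methylhex-4-enal | CC(C)(C)[Si](C)(C)OC/C=C(C)\CCC=O | intermediate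
4 | methyl acrylate | C=CC(=O)OC | starting material
5 | methyl (6Z)-8-(tert-butyldimethylsilyloxy)-3-hydroxy-6-methyl-2-methylideneoct-6-enoate (racemic carbinol) | CC(C)(C)[Si](C)(C)OC/C=C(C)\CCC(O)C(=C)C(=O)OC | intermediate
6 | methyl (2Z,6Z)-2-(bromomethyl)-8-(tert-butyldimethylsilyloxy)-6-methylocta-2,6-dienoate | CC(C)(C)[Si](C)(C)OC/C=C(C)\CC/C=C(/C(=O)OC)CBr | intermediate
7 | methyl (2E,6Z)-8-(tert-butyldimethylsilyloxy)-2-formyl-6-methylocta-2,6-dienoate | CC(C)(C)[Si](C)(C)OC/C=C(C)\CC/C=C(/C(=O)OC)C=O | intermediate
8 | allyl methoxymethyl ether, 3-(methoxymethoxy)prop-1-ene | C=CCOCOC | starting material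
9 | [(Z)-3-(methoxymethoxy)allyl]diisopinocampheylborane (from (−)-α-pinene series) | COCO/C=C\CB([C@H]1C[C@H]2C[C@@H]([C@@H]1C)C2(C)C)[C@H]1C[C@H]2C[C@@H]([C@@H]1C)C2(C)C | intermediate
10 | methyl (2E,6Z)-8-(tert-butyldimethylsilyloxy)-2-[(1S,2S)-1-hydroxy-2-(methoxymethoxy)but-3-en-1-yl]-6-methylocta-2,6-dienoate | CC(C)(C)[Si](C)(C)OC/C=C(C)\CC/C=C(/C(=O)OC)[C@H](O)[C@@H](OCOC)C=C | intermediate
11 | methyl (2E,6Z)-2-[(1S,2S)-1-acetoxy-2-(methoxymethoxy)but-3-en-1-yl]-8-(tert-butyldimethylsilyloxy)-6-methylocta-2,6-dienoate | CC(C)(C)[Si](C)(C)OC/C=C(C)\CC/C=C(/C(=O)OC)[C@H](OC(C)=O)[C@@H](OCOC)C=C | intermediate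
12 | methyl (2E,6Z)-2-[(1S,2S)-1-acetoxy-2-hydroxybut-3-en-1-yl]-8-(tert-butyldimethylsilyloxy)-6-methylocta-2,6-dienoate | CC(C)(C)[Si](C)(C)OC/C=C(C)\CC/C=C(/C(=O)OC)[C@H](OC(C)=O)[C@@H](O)C=C | intermediate
13 | methyl 2-(bromomethyl)acrylate | C=C(CBr)C(=O)OC | starting material
14 | methyl (2Z,4S,5S,6E,10Z)-5-acetoxy-2-(bromomethyl)-12-(tert-butyldimethylsilyloxy)-4-hydroxy-6-(methoxycarbonyl)-10-methyldodeca-2,6,10-trienoate | CC(C)(C)[Si](C)(C)OC/C=C(C)\CC/C=C(/C(=O)OC)[C@H](OC(C)=O)[C@@H](O)/C=C(\CBr)C(=O)OC | intermediate
15 | methyl (2Z,4S,5S,6E,10Z)-5-acetoxy-2-(bromomethyl)-12-(tert-butyldimethylsilyloxy)-6-(methoxycarbonyl)-4-(methacryloyloxy)-10-methyldodeca-2,6,10-trienoate | CC(C)(C)[Si](C)(C)OC/C=C(C)\CC/C=C(/C(=O)OC)[C@H](OC(C)=O)[C@@H](OC(=O)C(C)=C)/C=C(\CBr)C(=O)OC | intermediate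
16 | methyl (2Z,4S,5S,6E,10Z)-5-acetoxy-2-(bromomethyl)-12-hydroxy-6-(methoxycarbonyl)-4-(methacryloyloxy)-10-methyldodeca-2,6,10-trienoate | OC/C=C(C)\CC/C=C(/C(=O)OC)[C@H](OC(C)=O)[C@@H](OC(=O)C(C)=C)/C=C(\CBr)C(=O)OC | intermediate
17 | methyl (2Z,4S,5S,6E,10Z)-5-acetoxy-2-(bromomethyl)-6-(methoxycarbonyl)-4-(methacryloyloxy)-10-methyl-12-oxododeca-2,6,10-trienoate | O=C/C=C(C)\CC/C=C(/C(=O)OC)[C@H](OC(C)=O)[C@@H](OC(=O)C(C)=C)/C=C(\CBr)C(=O)OC | intermediate
18 | allylzinc bromide derived from 17 (zinc on C13) | O=C/C=C(C)\CC/C=C(/C(=O)OC)[C@H](OC(C)=O)[C@@H](OC(=O)C(C)=C)/C=C(\C[Zn]Br)C(=O)OC | intermediate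
19 | methyl (6S,7S,8S,9S)-9-acetoxy-6-hydroxy-7-[1-(methoxycarbonyl)ethenyl]-8-(methacryloyloxy)-4-methylcyclodeca-1(10),4-diene-10-carboxylate, both ring double bonds ring-cis | C=C(C)C(=O)O[C@H]1[C@@H](C(=C)C(=O)OC)[C@@H](O)/C=C(C)\CC/C=C(/C(=O)OC)[C@@H]1OC(C)=O | intermediate
20 | methyl (4R,5S,6R,7S,8S,9S)-9-acetoxy-4,5-epoxy-6-hydroxy-7-[1-(methoxycarbonyl)ethenyl]-8-(methacryloyloxy)-4-methylcyclodec-1(10)-ene-10-carboxylate | C=C(C)C(=O)O[C@H]1[C@@H](C(=C)C(=O)OC)[C@@H](O)[C@@H]2O[C@]2(C)CC/C=C(/C(=O)OC)[C@@H]1OC(C)=O | intermediate
21 | CNP0153978.6, (4R,5S,6R,7R,8S,9S)-9-acetoxy-4,5-epoxy-8-(methacryloyloxy)-14-methoxy-14-oxogermacra-1(10),11(13)-dien-12,6-olide | C=C(C)C(=O)O[C@H]1[C@H]2C(=C)C(=O)O[C@H]2[C@@H]2O[C@]2(C)CC/C=C(/C(=O)OC)[C@@H]1OC(C)=O | target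

## Step count and least certain steps

Total step count: 15. Longest linear sequence: 15 (from nerol 1).

**Step 13 (key step).** The most likely failure is intermolecular reaction of the allylzinc with a second molecule, because closure of a ten-membered ring is slow. The second is loss of facial or syn selectivity, because allylzinc species equilibrate between geometric isomers and the ring tether may override the A1,3 model.

The fallback replaces the configurationally labile organozinc by an isolable, geometrically defined allylboronate that reacts only through a closed transition state and can be heated at extreme dilution. It sets out from 16. Borylation with B2pin2 and Pd2(dba)3 through the π-allyl complex of divalent palladium gives the linear allylboronate alcohol F1. TEMPO and PhI(OAc)2 oxidation gives the allylboronate enal F2. Warming F2 in dilute toluene, followed by a mild aqueous work-up, should lead back to 19.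

**Step 14.** Facial selectivity may be poor if the ring holds O6–H away from the olefin. The directing group is lost altogether if 19 lactonises early.

The fallback sets the oxirane by reagent control before the ring is closed. It sets out from 16. Sharpless epoxidation with L-(+)-diethyl tartrate, Ti(OiPr)4 and t-BuOOH gives the (4R,5S) epoxy alcohol F3. TEMPO and PhI(OAc)2 oxidation gives the epoxy aldehyde F4. Zinc-mediated closure as in step 13 comes back at 20. The price is that C6 is then set by addition to an α-oxygenated aldehyde.

**Step 9.** The allylic, oxygen-flanked vinyl group may be slow to react, the catalyst may decay on the allylic bromide, and the terminal olefin may homodimerise.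

The fallback builds the same unit by carbonyl addition, as in steps 3 and 4. It sets out from 11. Ozonolysis of the vinyl group gives the aldehyde F5. Low-temperature addition of the α-(methoxycarbonyl)vinylaluminium reagent, made from methyl propiolate, i-Bu2AlH and 4-methylmorpholine N-oxide, gives the hydroxy acrylate F6 without base. NBS and Me2S give the bromomethyl enoate F7. Cleavage of the acetal with B-bromocatecholborane comes back at 14.

**Step 2.** Ozone may also attack the C4=C5 double bond, because both olefins are trisubstituted and differ only through the inductive effect of O6.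

The fallback separates selection from cleavage. It sets out from 2. One equivalent of mCPBA at low temperature gives the terminal epoxide F8, and H5IO6 in THF and water cleaves it to 3.

**Step 15.** The base may promote acyl migration between O8 and O6, epoxide migration towards O6, or conjugate addition, all in competition with lactonisation.

The fallback reverses the last two steps. It sets out from 19, which is lactonised on silica gel or in warm toluene to the 4,5-deoxy lactone F9. Peripheral mCPBA epoxidation of its only electron-rich double bond then comes back at 21, with the face now set by the ring conformation rather than by O6–H.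

## Further compounds

F1 | step 13 | allylboronate alcohol (pinacol boronate on C13 in place of bromine in 16) | OC/C=C(C)\CC/C=C(/C(=O)OC)[C@H](OC(C)=O)[C@@H](OC(=O)C(C)=C)/C=C(\CB1OC(C)(C)C(C)(C)O1)C(=O)OC
F2 | step 13 | allylboronate enal (pinacol boronate on C13 in place of bromine in 17) | O=C/C=C(C)\CC/C=C(/C(=O)OC)[C@H](OC(C)=O)[C@@H](OC(=O)C(C)=C)/C=C(\CB1OC(C)(C)C(C)(C)O1)C(=O)OC
F3 | step 14 | (4R,5S)-4,5-epoxy alcohol derived from 16 | OC[C@@H]1O[C@]1(C)CC/C=C(/C(=O)OC)[C@H](OC(C)=O)[C@@H](OC(=O)C(C)=C)/C=C(\CBr)C(=O)OC
F4 | step 14 | (4R,5R)-4,5-epoxy aldehyde derived from F3 | O=C[C@@H]1O[C@]1(C)CC/C=C(/C(=O)OC)[C@H](OC(C)=O)[C@@H](OC(=O)C(C)=C)/C=C(\CBr)C(=O)OC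
F5 | step 9 | C7 aldehyde from ozonolysis of 11 | CC(C)(C)[Si](C)(C)OC/C=C(C)\CC/C=C(/C(=O)OC)[C@H](OC(C)=O)[C@@H](OCOC)C=O
F6 | step 9 | C7 hydroxy acrylate (carbinol configuration undefined) | CC(C)(C)[Si](C)(C)OC/C=C(C)\CC/C=C(/C(=O)OC)[C@H](OC(C)=O)[C@@H](OCOC)C(O)C(=C)C(=O)OC
F7 | step 9 | O8 methoxymethyl ether of 14 | CC(C)(C)[Si](C)(C)OC/C=C(C)\CC/C=C(/C(=O)OC)[C@H](OC(C)=O)[C@@H](OCOC)/C=C(\CBr)C(=O)OC
F8 | step 2 | 6,7-epoxide of 2 (racemic) | CC1(C)OC1CC/C(C)=C\CO[Si](C)(C)C(C)(C)C
F9 | step 15 | 4,5-deoxy lactone (21 without the oxirane oxygen, C4=C5 ring-cis) | C=C(C)C(=O)O[C@H]1[C@H]2C(=C)C(=O)O[C@H]2/C=C(C)\CC/C=C(/C(=O)OC)[C@@H]1OC(C)=O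
A1 | alternative 1 | seco-diene for ring-closing metathesis at C1=C10 | C=C(C)C(=O)O[C@H]([C@@H](OC(C)=O)C(=C)C(=O)OC)[C@H]1C(=C)C(=O)O[C@H]1[C@@H]1O[C@]1(C)CCC=C
A2 | alternative 2 | cis-1-vinyl-2-isopropenylcyclohexanol with silyloxy groups on C6, C8, C9 and isopropenyl on C7 | C=C[C@@]1(O)[C@H](O[Si](C)(C)C(C)(C)C)[C@@H](O[Si](C)(C)C(C)(C)C)[C@@H](C(C)=C)[C@@H](O[Si](C)(C)C(C)(C)C)[C@H]1C(C)=C
A3 | alternative 2 | ring-expanded enol triflate (C1=C10 ring-cis, C4=C5 ring-trans) | FC(F)(F)S(=O)(=O)O/C1=C/CC/C(C)=C/[C@H](O[Si](C)(C)C(C)(C)C)[C@H](C(C)=C)[C@H](O[Si](C)(C)C(C)(C)C)[C@H]1O[Si](C)(C)C(C)(C)C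
A4 | alternative 3 | methyl 4a-hydroxy-6-methyl-1,4,4a,7,8,8a-hexahydronaphthalene-1-carboxylate, cis-fused (racemic, one enantiomer drawn) | COC(=O)[C@H]1C=CC[C@]2(O)C=C(C)CC[C@H]12
A5 | alternative 3 | achiral all ring-cis methyl 4-methyl-6-oxocyclodeca-1(10),4,8-triene-10-carboxylate (germacrane numbers) | COC(=O)/C1=C/CC/C(C)=C\C(=O)C/C=C\1
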